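**Plan**

1. Retrosynthesis: the side-chain C2′–C3′ bond is cut first (B-alkyl Suzuki–Miyaura), giving a 2-vinylchroman and a (2Z,6E)-iodo-dienoate. After C4 is raised to a ketone, the C2–C3 and O1–C8a bonds of the pyran ring are cut together, giving an aryl methyl ketone enolsilane and methyl pyruvate.
2. Enabling feature: in the pyran ring (ring B) O1 stands 1,3 to the benzylic carbon C4. With C4 as a carbonyl, C2–C3 is an aldol bond, and C8a of the benzene ring (ring A), ortho to that carbonyl, is an SNAr site when it carries fluorine. The CH3 and the chain carbon on C2 map onto the CH3 and ester carbon of pyruvate.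
3. Forward order: ring A is bought as 3-fluoro-5-methylphenol and acetylated at C4a. Ring B is closed in the key step. The C4 carbonyl and the benzyl group are then removed together, the ester becomes a vinyl group, and the chain is joined last.
4. Stereochemistry: C2 comes from the ligand-controlled copper-catalysed aldol addition. The 3′E alkene comes from a syn carboalumination and the 7′Z enoate from a Still–Gennari olefination; both are carried through a stereoretentive coupling.

Key step: step 5

Remark: chroman atoms are numbered O1, C2–C4, C4a, C5–C8, C8a and the chain C1′–C8′ outward from C2. The facial sense of the copper catalyst is assumed from the square-planar pyruvate chelate model ((S,S) ligand, si-face attack); the antipodal ligand would be used if the sense proved opposite.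

**Route**

Step 1
Reactants: 1 3-fluoro-5-methylphenol
Product: 2 4-bromo-3-fluoro-5-methylphenol
Conditions: NBS (1.0 equiv), MeCN, −20 → 0 °C
Reagents that add atoms: N-bromosuccinimide, BrN1C(=O)CCC1=O
Why: Electrophilic aromatic bromination in which the hydroxyl group directs para, to the ring carbon between fluorine and methyl, as in the para-bromination of 3,5-disubstituted phenols; no stereocentre is formed.

Step 2
Reactants: 2 4-bromo-3-fluoro-5-methylphenol
Product: 3 5-(benzyloxy)-2-bromo-1-fluoro-3-methylbenzene
Conditions: BnBr, K2CO3, DMF, rt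
Reagents that add atoms: benzyl bromide, BrCc1ccccc1
Why: Williamson ether synthesis; the benzyl ether tolerates the organolithium, Lewis-acid and fluoride steps and is later lost in the same hydrogenolysis that removes the C4 carbonyl.

Step 3
Reactants: 3 5-(benzyloxy)-2-bromo-1-fluoro-3-methylbenzene; 4 N-methoxy-N-methylacetamide
Product: 6 1-[4-(benzyloxy)-2-fluoro-6-methylphenyl]ethan-1-one, via aryllithium 5 (not isolated)
Conditions: n-BuLi, THF, −78 °C; then 4, −78 → 0 °C; 1 M HCl
Reagents that add atoms: none
Why: Bromine–lithium exchange followed by Weinreb ketone synthesis; at −78 °C the ortho-fluoro aryllithium should not eliminate LiF, and the chelated tetrahedral adduct prevents over-addition.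

Step 4
Reactants: 6 1-[4-(benzyloxy)-2-fluoro-6-methylphenyl]ethan-1-one
Product: 7 ({1-[4-(benzyloxy)-2-fluoro-6-methylphenyl]ethenyl}oxy)trimethylsilane
Conditions: Me3SiOTf, Et3N, CH2Cl2, 0 °C
Reagents that add atoms: trimethylsilyl trifluoromethanesulfonate, C[Si](C)(C)OS(=O)(=O)C(F)(F)F
Why: Soft enolisation and O-silylation (silyl enol ether formation) of the methyl ketone, whose only enolisable position is the acetyl methyl group that becomes C3.

Step 5
Reactants: 7 ({1-[4-(benzyloxy)-2-fluoro-6-methylphenyl]ethenyl}oxy)trimethylsilane; 8 methyl pyruvate (1.1 equiv)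
Product: 10 methyl (2S)-7-(benzyloxy)-2,5-dimethyl-4-oxochromane-2-carboxylate, via silyl aldol ether 9 (not isolated)
Conditions: Cu(OTf)2 (10 mol %), (S,S)-2,2′-(propane-2,2-diyl)bis(4-tert-butyl-4,5-dihydro-1,3-oxazole) (11 mol %), THF, −78 °C; then DMF, tetrabutylammonium difluorotriphenylsilicate (0.3 equiv), −40 → 0 °C; AcOH quench
Reagents that add atoms: none
Why: Proposed new method: divalent copper bound to the C2-symmetric bis(oxazoline) holds methyl pyruvate as a five-membered chelate through its keto and ester oxygens, the terminal carbon of enolsilane 7 adds to the exposed si face of the keto carbon (Mukaiyama aldol, C2–C3 bond) and silyl transfer gives the tertiary silyl ether 9; fluoride then removes the trimethylsilyl group and the tertiary alkoxide attacks the fluorine-bearing ring carbon ortho to the ketone by addition–elimination through a Meisenheimer enolate (O1–C8a bond), the expelled fluoride desilylating the next molecule of 9 so that fluorotrimethylsilane is the only stoichiometric by-product. The closest known reaction types are the copper bis(oxazoline)-catalysed aldol addition of ketone enolsilanes to pyruvate esters and the fluoride-catalysed condensation of silyl ethers with carbonyl-activated aryl fluorides; their merger into one enantioselective annulation with a tertiary aldol silyl ether as the nucleophile is the new element. The one ring closed is the dihydropyranone ring B, by 6-exo-trig attack of oxygen on the aromatic carbon. The one new stereocentre, C2, is set in the aldol event by the ligand (reagent control through two-point binding of the 1,2-dicarbonyl unit) and should be (S), the descriptor changing to (R) in the target only because the final chain ranks below C3 whereas the ester ranks above it; the ring closure does not touch it. The step needs ring closure to outrun retro-aldol cleavage of the tertiary alkoxide and needs the product not to open by E1cB loss of the aryloxide, and this is secured by the ketone ortho to fluorine (fast SNAr at or below 0 °C), by the single ortho fluorine (one possible site) and by a medium whose only base is a catalytic amount of alkoxide that is quenched with acetic acid at the end.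

Step 6
Reactants: 10 methyl (2S)-7-(benzyloxy)-2,5-dimethyl-4-oxochromane-2-carboxylate
Product: 11 methyl (2S)-7-hydroxy-2,5-dimethylchromane-2-carboxylate
Conditions: H2 (4 atm), Pd/C (10 %), MeOH–AcOH, cat. HCl, 40 °C
Reagents that add atoms: none
Why: Catalytic hydrogenolysis cleaves the benzyl ether and reduces the electron-rich aryl ketone through the benzylic alcohol to the C4 methylene, which removes the activating carbonyl; the quaternary C2 has no cleavable benzylic bond and keeps its configuration.

Step 7
Reactants: 11 methyl (2S)-7-hydroxy-2,5-dimethylchromane-2-carboxylate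
Product: 12 methyl (2S)-2,5-dimethyl-7-[(triisopropylsilyl)oxy]chromane-2-carboxylate
Conditions: i-Pr3SiCl, imidazole, DMF, rt
Reagents that add atoms: chlorotriisopropylsilane, CC(C)[Si](Cl)(C(C)C)C(C)C
Why: Silylation of the phenol as its triisopropylsilyl ether, which should withstand the hydride, ylide, borane and aqueous-base conditions that follow and leaves with fluoride at the end.

Step 8
Reactants: 12 methyl (2S)-2,5-dimethyl-7-[(triisopropylsilyl)oxy]chromane-2-carboxylate
Product: 13 (2S)-2,5-dimethyl-7-[(triisopropylsilyl)oxy]chromane-2-carbaldehyde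
Conditions: i-Bu2AlH (1.1 equiv), CH2Cl2, −78 °C; aq. potassium sodium tartrate
Reagents that add atoms: none
Why: Partial reduction of the α-aryloxy ester with i-Bu2AlH at −78 °C stops at the aldehyde because the chelated aluminium hemiacetal persists until work-up; C2 is quaternary and cannot epimerise.

Step 9
Reactants: 13 (2S)-2,5-dimethyl-7-[(triisopropylsilyl)oxy]chromane-2-carbaldehyde
Product: 14 {[(2S)-2-ethenyl-2,5-dimethylchroman-7-yl]oxy}triisopropylsilane
Conditions: Ph3PCH3Br, KN(SiMe3)2, THF, 0 °C; then 13, 0 °C → rt
Reagents that add atoms: methyltriphenylphosphonium bromide, C[P+](c1ccccc1)(c1ccccc1)c1ccccc1.[Br-]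
Why: Wittig methylenation of the non-enolisable aldehyde gives the terminal alkene that supplies C1′ and C2′ of the chain.

Step 10
Reactants: 15 pent-4-yn-1-ol
Product: 17 (4E)-5-iodo-4-methylpent-4-en-1-ol, via alkenylalane 16 (not isolated)
Conditions: Me3Al (3 equiv), Cp2ZrCl2 (0.25 equiv), CH2Cl2, 0 °C → rt; then I2, THF, −30 → 0 °C; aq. K2CO3
Reagents that add atoms: trimethylaluminium, C[Al](C)C; iodine, II
Why: Zirconium-catalysed carboalumination (Negishi carboalumination) adds methyl and aluminium syn across the terminal alkyne with aluminium on the terminal carbon, and iodinolysis with retention gives the E trisubstituted vinyl iodide.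

Step 11
Reactants: 17 (4E)-5-iodo-4-methylpent-4-en-1-ol
Product: 18 (4E)-5-iodo-4-methylpent-4-enal
Conditions: Dess–Martin periodinane, CH2Cl2, 0 °C → rt
Reagents that add atoms: none
Why: Dess–Martin oxidation of the primary alcohol to the aldehyde under neutral conditions that leave the vinyl iodide untouched.

Step 12
Reactants: 18 (4E)-5-iodo-4-methylpent-4-enal; 19 methyl 2-[bis(2,2,2-trifluoroethoxy)phosphoryl]propanoate
Product: 20 methyl (2Z,6E)-7-iodo-2,6-dimethylhepta-2,6-dienoate
Conditions: 19, KN(SiMe3)2, 18-crown-6, THF, −78 °C; then 18, −78 °C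
Reagents that add atoms: none
Why: Still–Gennari olefination, in which the bis(trifluoroethyl) phosphonate with a dissociated potassium counter-ion eliminates under kinetic control to give the Z trisubstituted enoate.

Step 13
Reactants: 14 {[(2S)-2-ethenyl-2,5-dimethylchroman-7-yl]oxy}triisopropylsilane; 20 methyl (2Z,6E)-7-iodo-2,6-dimethylhepta-2,6-dienoate
Product: 22 methyl (2Z,6E)-9-{(2R)-2,5-dimethyl-7-[(triisopropylsilyl)oxy]chroman-2-yl}-2,6-dimethylnona-2,6-dienoate, via alkylborane 21 (not isolated)
Conditions: 9-BBN-H, THF, rt; then aq. K3PO4, 20, Pd(dppf)Cl2 (5 mol %), AsPh3, DMF, rt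
Reagents that add atoms: none
Why: B-alkyl Suzuki–Miyaura coupling, in which 9-BBN-H adds anti-Markovnikov to the monosubstituted alkene and the palladium-catalysed coupling with the vinyl iodide proceeds with retention of the E geometry while the ester, the Z enoate and the silyl ether are tolerated.

Step 14
Reactants: 22 methyl (2Z,6E)-9-{(2R)-2,5-dimethyl-7-[(triisopropylsilyl)oxy]chroman-2-yl}-2,6-dimethylnona-2,6-dienoate
Product: 23 methyl (2Z,6E)-9-[(2R)-7-hydroxy-2,5-dimethylchroman-2-yl]-2,6-dimethylnona-2,6-dienoate
Conditions: Bu4NF, AcOH, THF, 0 °C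
Reagents that add atoms: none
Why: Fluoride-mediated cleavage of the aryl silyl ether, buffered with acetic acid so that the Z enoate and the methyl ester are not touched, should give the target.

**Compound list**

1 | 3-fluoro-5-methylphenol | Cc1cc(O)cc(F)c1 | starting material
2 | 4-bromo-3-fluoro-5-methylphenol | Cc1cc(O)cc(F)c1Br | intermediate
3 | 5-(benzyloxy)-2-bromo-1-fluoro-3-methylbenzene | Cc1cc(OCc2ccccc2)cc(F)c1Br | intermediate
4 | N-methoxy-N-methylacetamide | CC(=O)N(C)OC | starting material
5 | [4-(benzyloxy)-2-fluoro-6-methylphenyl]lithium (aryllithium, not isolated) | [Li]c1c(C)cc(OCc2ccccc2)cc1F | intermediate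
6 | 1-[4-(benzyloxy)-2-fluoro-6-methylphenyl]ethan-1-one | CC(=O)c1c(C)cc(OCc2ccccc2)cc1F | intermediate
7 | ({1-[4-(benzyloxy)-2-fluoro-6-methylphenyl]ethenyl}oxy)trimethylsilane | C=C(O[Si](C)(C)C)c1c(C)cc(OCc2ccccc2)cc1F | intermediate
8 | methyl pyruvate (methyl 2-oxopropanoate) | COC(=O)C(C)=O | starting material
9 | methyl (2S)-4-[4-(benzyloxy)-2-fluoro-6-methylphenyl]-2-methyl-4-oxo-2-[(trimethylsilyl)oxy]butanoate (silyl aldol ether, not isolated) | COC(=O)[C@](C)(CC(=O)c1c(C)cc(OCc2ccccc2)cc1F)O[Si](C)(C)C | intermediate
10 | methyl (2S)-7-(benzyloxy)-2,5-dimethyl-4-oxochromane-2-carboxylate | COC(=O)[C@]1(C)CC(=O)c2c(C)cc(OCc3ccccc3)cc2O1 | intermediate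
11 | methyl (2S)-7-hydroxy-2,5-dimethylchromane-2-carboxylate | COC(=O)[C@]1(C)CCc2c(C)cc(O)cc2O1 | intermediate
12 | methyl (2S)-2,5-dimethyl-7-[(triisopropylsilyl)oxy]chromane-2-carboxylate | COC(=O)[C@]1(C)CCc2c(C)cc(O[Si](C(C)C)(C(C)C)C(C)C)cc2O1 | intermediate
13 | (2S)-2,5-dimethyl-7-[(triisopropylsilyl)oxy]chromane-2-carbaldehyde | O=C[C@]1(C)CCc2c(C)cc(O[Si](C(C)C)(C(C)C)C(C)C)cc2O1 | intermediate
14 | {[(2S)-2-ethenyl-2,5-dimethylchroman-7-yl]oxy}triisopropylsilane | C=C[C@]1(C)CCc2c(C)cc(O[Si](C(C)C)(C(C)C)C(C)C)cc2O1 | intermediate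
15 | pent-4-yn-1-ol | C#CCCCO | starting material
16 | [(1E)-5-(dimethylalumanyloxy)-2-methylpent-1-en-1-yl]dimethylalumane (alkenylalane, not isolated) | C[Al](C)/C=C(C)/CCCO[Al](C)C | intermediate
17 | (4E)-5-iodo-4-methylpent-4-en-1-ol | OCCC/C(C)=C/I | intermediate
18 | (4E)-5-iodo-4-methylpent-4-enal | O=CCC/C(C)=C/I | intermediate
19 | methyl 2-[bis(2,2,2-trifluoroethoxy)phosphoryl]propanoate | COC(=O)C(C)P(=O)(OCC(F)(F)F)OCC(F)(F)F | starting material
20 | methyl (2Z,6E)-7-iodo-2,6-dimethylhepta-2,6-dienoate | COC(=O)/C(C)=C\CC/C(C)=C/I | intermediate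
21 | 9-{2-[(2R)-2,5-dimethyl-7-(triisopropylsilyloxy)chroman-2-yl]ethyl}-9-borabicyclo[3.3.1]nonane (alkylborane, not isolated) | C1CCC2CCCC1B2CC[C@]1(C)CCc2c(C)cc(O[Si](C(C)C)(C(C)C)C(C)C)cc2O1 | intermediate
22 | methyl (2Z,6E)-9-{(2R)-2,5-dimethyl-7-[(triisopropylsilyl)oxy]chroman-2-yl}-2,6-dimethylnona-2,6-dienoate | COC(=O)/C(C)=C\CC/C(C)=C/CC[C@]1(C)CCc2c(C)cc(O[Si](C(C)C)(C(C)C)C(C)C)cc2O1 | intermediate
23 | methyl (2Z,6E)-9-[(2R)-7-hydroxy-2,5-dimethylchroman-2-yl]-2,6-dimethylnona-2,6-dienoate | COC(=O)/C(C)=C\CC/C(C)=C/CC[C@]1(C)CCc2c(C)cc(O)cc2O1 | target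

**Step count and risks**

Total step count: 14. Longest linear sequence: 11 (steps 1–9, 13, 14).

Steps most likely to fail:

Step 5. Retro-aldol cleavage of the tertiary alkoxide before ring closure, or base-induced opening and re-closure of the chromanone, would erode enantiopurity. Displacement of fluoride may also be slow because the flanking methyl group twists the carbonyl out of conjugation. The fallback sets out from 7 and 8 and returns to the route at 11, using known chemistry only. The aldol addition alone is run with the same copper catalyst and worked up with 1 M HCl to give methyl (2S)-4-[4-(benzyloxy)-2-fluoro-6-methylphenyl]-2-hydroxy-2-methyl-4-oxobutanoate F1. Ionic hydrogenation (Et3SiH, CF3CO2H, CH2Cl2, 0 °C) removes the ketone before any base is applied and gives methyl (2S)-4-[4-(benzyloxy)-2-fluoro-6-methylphenyl]-2-hydroxy-2-methylbutanoate F2, which can no longer fragment. KN(SiMe3)2 in DMF at 60 °C then closes ring B by intramolecular SNAr at the unactivated fluoroarene to give methyl (2S)-7-(benzyloxy)-2,5-dimethylchromane-2-carboxylate F3, which has no C4 carbonyl and cannot ring-open. Hydrogenolysis (H2, Pd/C, MeOH) gives 11.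

Step 13. Hydroboration next to the quaternary carbon and transmetalation of the β-quaternary alkylborane may be slow, so that protodeboronation or reduction of the vinyl iodide competes. The fallback sets out from 14 and returns at 22. Hydroboration (9-BBN-H, via 21) with oxidative work-up (NaBO3·4H2O, THF–H2O) gives 2-[(2S)-2,5-dimethyl-7-(triisopropylsilyloxy)chroman-2-yl]ethan-1-ol F4. Appel iodination (I2, PPh3, imidazole, CH2Cl2) gives {[(2S)-2-(2-iodoethyl)-2,5-dimethylchroman-7-yl]oxy}triisopropylsilane F5. Zinc insertion (Zn dust, LiCl, THF) gives the alkylzinc iodide {2-[(2S)-2,5-dimethyl-7-(triisopropylsilyloxy)chroman-2-yl]ethyl}(iodo)zinc F6. Negishi coupling with 20 under Pd(PPh3)4 (zerovalent palladium) in THF gives 22.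

Step 1. Bromine may attack ortho instead of para to the hydroxyl group, or a second bromination may occur. The fallback sets out from 1 and returns at 3. The phenol is benzylated first (BnBr, K2CO3, DMF) to give 1-(benzyloxy)-3-fluoro-5-methylbenzene F7. Bromination of this aryl ether with NBS in MeCN, where ether oxygen directs para without delivery of the electrophile to the ortho positions, gives 3.

**Further compounds**

F1 | step 5 | methyl (2S)-4-[4-(benzyloxy)-2-fluoro-6-methylphenyl]-2-hydroxy-2-methyl-4-oxobutanoate | COC(=O)[C@](C)(CC(=O)c1c(C)cc(OCc2ccccc2)cc1F)O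
F2 | step 5 | methyl (2S)-4-[4-(benzyloxy)-2-fluoro-6-methylphenyl]-2-hydroxy-2-methylbutanoate | COC(=O)[C@](C)(CCc1c(C)cc(OCc2ccccc2)cc1F)O
F3 | step 5 | methyl (2S)-7-(benzyloxy)-2,5-dimethylchromane-2-carboxylate | COC(=O)[C@]1(C)CCc2c(C)cc(OCc3ccccc3)cc2O1
F4 | step 13 | 2-[(2S)-2,5-dimethyl-7-(triisopropylsilyloxy)chroman-2-yl]ethan-1-ol | OCC[C@]1(C)CCc2c(C)cc(O[Si](C(C)C)(C(C)C)C(C)C)cc2O1
F5 | step 13 | {[(2S)-2-(2-iodoethyl)-2,5-dimethylchroman-7-yl]oxy}triisopropylsilane | ICC[C@]1(C)CCc2c(C)cc(O[Si](C(C)C)(C(C)C)C(C)C)cc2O1
F6 | step 13 | {2-[(2S)-2,5-dimethyl-7-(triisopropylsilyloxy)chroman-2-yl]ethyl}(iodo)zinc | I[Zn]CC[C@]1(C)CCc2c(C)cc(O[Si](C(C)C)(C(C)C)C(C)C)cc2O1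
F7 | step 1 | 1-(benzyloxy)-3-fluoro-5-methylbenzene | Cc1cc(OCc2ccccc2)cc(F)c1
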